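## Structural features

The target has one ring, the flat 2,4,6-trihydroxyphenyl ring C1'–C6'. It is joined at C1' through the ketone carbon C1 to an unbranched C18 chain. Along the chain follow four methylenes (C2–C5), the isolated alkene C6=C7 (Z), C8H2, the carbinol C9 (R), the conjugated diene C10=C11 (E)/C12=C13 (Z), the bis-allylic C14H2, the alkene C15=C16 (Z) and the ethyl end C17–C18. C9 is the only stereocentre, has no stereogenic neighbour and lies nine bonds from the ring, so nothing in the molecule can direct its formation. The dienyl carbinol C9–C13 is the most fragile part: acid ionises it to a pentadienyl cation (racemisation, transposition, loss of water), and radicals, light or metals turn the E,Z-diene into the E,E-diene. C14H2 autoxidises easily, C8H2 would be doubly activated if C9 ever became a ketone, and the ring carbons C3' and C5' are strong carbon nucleophiles towards formaldehyde and similar electrophiles. The aryl ketone bond C1–C1' is ordinary; the real difficulty is to place four alkenes of three kinds (isolated Z, conjugated E,Z, skipped Z) with full geometric control around a lone, remote stereocentre. The key step exploits the unit C9(OH)–C10=C11(E)–C12=C13(Z), which is the oxygenated and transposed form of a skipped diene C9=C10(Z)–C11H2–C12=C13(Z). Taking the oxygen away therefore turns the chain into the all-Z 6,9,12,15-tetraene of a commercial C18 fatty acid, which is the fingerprint of a lipoxygenase and the presumed biosynthesis.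

## Logic of the disconnections

**11 ⇒ 10.** No skeletal bond is cut; the C9–OH is traced back to C9–O–OH. The reason is that dioxygen as the oxygen source delivers a hydroperoxide. The cut gains nothing in the skeleton, but it opens the key cut. The forward step needs a reductant that breaks only O–O. It must leave C9–O (and with it the configuration), the ketone C1 and the E,Z-diene untouched.

**10 ⇒ 9 (key disconnection).** The C9–O bond is cut, C10=C11 (E) is moved back to C9=C10 (Z), and a hydrogen is returned to C11.
- Gain: the stereocentre, the E alkene and the conjugation all vanish in one operation. The precursor is achiral and carries four alike Z alkenes that come ready-made from the pool.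
- Timing: the fragile dienyl carbinol appears only in the last flask, in buffer near neutrality, so it needs no protecting group.
- Demand on the forward step: one of three bis-allylic methylenes (C11, not C8 or C14), one of the two ends of the pentadienyl system (C9, not C13) and one face. No small reagent can meet this, but an R-selective lipoxygenase is built for it.
- In one sentence: a 9R-lipoxygenase dioxygenates the achiral all-Z tetraene 9 at C9. This sentence does not fit the olefination and coupling routes that would be drawn first.

**9 ⇒ 8.** The three phenolic O–H bonds are traced back to O–CH2OMe. The ring has to serve as a carbanion in the joining step and cannot carry acidic hydrogens there. The acid needed for the removal is placed before the key step. There it meets only isolated Z alkenes, which tolerate it, and not the dienyl carbinol, which would not.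

**8 ⇒ 7 ⇒ 6 + 3.** The bond C1–C1' is cut. It is the only bond between the two halves, and cutting it gives a symmetric arene and a derivative of the natural chain. The forward step needs a single addition to the acyl carbon without over-addition. It must also proceed without deprotonation at C2, C8, C11 or C14.

**6 ⇒ 5 ⇒ 4.** The C–Li bond goes back to C–H and the three O–C acetal bonds go back to the free triol. The three ring C–H positions of 5 are equivalent and each lies between two directing oxygens, so no regiochemical question arises. The forward alkylation must go to oxygen and not to ring carbon.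

**3 ⇒ 2 ⇒ 1.** The bond C1–N is cut. The acyl carbon is activated under neutral conditions that cannot move or isomerise the skipped alkenes. The result is a commercial acid that already holds C1–C18 and all four alkene positions.

## Other disconnections considered

**Alternative 1:** (the first that comes to mind) The cut is at C12=C13. The forward key step is a Z-selective Wittig reaction of the γ-silyloxy enal A1 (C1–C12, ring attached and protected) with the ylide from the phosphonium salt A2 (C13–C18).
- C9 would have to be bought from the chiral pool or set in a separate asymmetric step. C6=C7 and C10=C11 would each need an olefination or a semi-reduction of their own.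
- Every alkene and the carbinol thus costs its own bond-forming step plus redox and protecting-group steps, which makes the route several times longer than the chosen one.
- A1 can lose silanol by an E1cB path under the basic ylide conditions, and a Z/E mixture at a conjugated diene is hard to purify.
- The last step would have to free three phenols in the presence of the acid-labile dienyl carbinol. The chosen plan avoids this conflict by its order of events.

**Alternative 2:** The cut is at C9–H. The forward key step is an enantioselective 1,2-reduction (ketoreductase or CBS reduction) of the 9-oxo dienone A3, itself assembled by an olefination at C10=C11.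
- The stereocentre would be set late and with good reagents, but the structure speaks against the precursor. In A3 the methylene C8 lies between the ketone C9 and the alkene C6=C7, so enolisation should draw the 6Z alkene into conjugation and erase its position and geometry.
- The Z-enal needed for the olefination is prone to Z-to-E drift, and the two ketones C1 and C9 must be told apart.
- The plan settles only the stereocentre. All four alkenes would still be built one by one.

**Alternative 3:** The cut is at C11–C12. The forward key step is a Sonogashira coupling of the (R,E)-vinyl iodide A4 with (Z)-hept-4-en-1-yne A5 to the dienyne A6. A Z-selective semi-reduction of the C12≡C13 triple bond with Zn(Cu/Ag) follows.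
- The coupling itself is reliable and fixes the E alkene. A4, however, needs a separate asymmetric step for C9 and a separate construction of C6=C7.
- The semi-reduction must pick one π-system out of four without over-reduction or isomerisation.
- The same end-game conflict between phenol deprotection and the dienyl carbinol remains.
- In step count and in the number of selectivity problems it is inferior to a plan that takes all alkene positions from one commercial chain.

Key step: step 5

Assumption: 1 is bought as the all-Z acid. The 9R-lipoxygenase (linolenate 9R-lipoxygenase class, EC 1.13.11.61, lipoxygenase domain only, obtained by routine expression in E. coli) is treated as a catalyst and not counted as a step.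

## Steps

Step 1
Reactants: 1 stearidonic acid, (6Z,9Z,12Z,15Z)-octadeca-6,9,12,15-tetraenoic acid
Product: 3 (6Z,9Z,12Z,15Z)-N-methoxy-N-methyloctadeca-6,9,12,15-tetraenamide, via acyl imidazolide 2 (not isolated)
Conditions: CDI (1.1 equiv), CH2Cl2, rt, 1 h; then MeNH(OMe)·HCl (1.5 equiv), rt, 12 h, Ar, dark
Reagents that add atoms: N,O-dimethylhydroxylamine hydrochloride, CNOC.Cl; 1,1'-carbonyldiimidazole, O=C(n1ccnc1)n1ccnc1 (its imidazolyl group stays only in 2)
Why: Amide formation through an acyl imidazolide (CDI activation); the medium is close to neutral and free of metals and radicals, so the four skipped Z alkenes and the bis-allylic methylenes should pass unchanged, and the imidazole set free serves as the base for the amine salt.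

Step 2
Reactants: 4 phloroglucinol (benzene-1,3,5-triol)
Product: 5 1,3,5-tris(methoxymethoxy)benzene
Conditions: NaH (3.6 equiv), DMF, 0 °C; MOMCl (3.6 equiv), 0 °C → rt
Reagents that add atoms: chloromethyl methyl ether, COCCl
Why: Williamson-type O-alkylation; the hard, oxocarbenium-like electrophile should prefer the phenoxide oxygens over the ring carbons, and the three hydroxyl groups are equivalent, so one product is expected.

Step 3
Reactants: 5 1,3,5-tris(methoxymethoxy)benzene; 3 (6Z,9Z,12Z,15Z)-N-methoxy-N-methyloctadeca-6,9,12,15-tetraenamide
Product: 8 (6Z,9Z,12Z,15Z)-1-[2,4,6-tris(methoxymethoxy)phenyl]octadeca-6,9,12,15-tetraen-1-one, via aryllithium 6 (not isolated), via tetrahedral lithium adduct 7 (not isolated)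
Conditions: 5 (1.3 equiv), n-BuLi (1.2 equiv), THF, 0 °C, 1 h; then 3 (1.0 equiv), −78 → 0 °C; sat. aq NH4Cl
Reagents that add atoms: n-butyllithium, [Li]CCCC (its lithium stays only in 6 and 7, not in 8)
Why: Directed ortho-metalation followed by a Weinreb ketone synthesis; each ring C–H of 5 lies between two coordinating OMOM groups and all three are equivalent, so one aryllithium forms, and the chelated adduct 7 holds until the quench, which prevents a second addition. The arene is used in excess so that no n-BuLi is left to attack the bis-allylic positions.

Step 4
Reactants: 8 (6Z,9Z,12Z,15Z)-1-[2,4,6-tris(methoxymethoxy)phenyl]octadeca-6,9,12,15-tetraen-1-one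
Product: 9 (6Z,9Z,12Z,15Z)-1-(2,4,6-trihydroxyphenyl)octadeca-6,9,12,15-tetraen-1-one
Conditions: aq HCl (cat., ca. 0.5 M final), MeOH, 40 °C, Ar, dark
Reagents that add atoms: none
Why: Acid-catalysed transacetalisation of the three aryl MOM ethers to methanol, which also takes up the formaldehyde unit as its dimethyl acetal; methanolic HCl is the medium in which polyunsaturated fatty acids are routinely esterified without alkene migration, and no acid-labile carbinol is present yet, which is the reason for placing this step before step 5.

Step 5
Reactants: 9 (6Z,9Z,12Z,15Z)-1-(2,4,6-trihydroxyphenyl)octadeca-6,9,12,15-tetraen-1-one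
Product: 11 (6Z,9R,10E,12Z,15Z)-9-hydroxy-1-(2,4,6-trihydroxyphenyl)octadeca-6,10,12,15-tetraen-1-one, via 9R-hydroperoxide 10 (not isolated)
Conditions: linolenate 9R-lipoxygenase (recombinant, cat.), O2 (1 atm), 50 mM borate buffer pH 8.5, 5% EtOH, 10 °C, 9 at ca. 1 mM; then TCEP (neutralised, 1.5 equiv), 0 °C; adjust to pH 6, extract with EtOAc
Reagents that add atoms: dioxygen, O=O (both oxygen atoms stay in 10, one in 11)
Why: Lipoxygenase dioxygenation (non-heme iron dioxygenase); the closest known reaction types are the conversion of α-linolenate, whose C9–C18 segment is identical with that of 9, into its (9R,10E,12Z,15Z)-9-hydroperoxide, and the oxygenation of ester- and amide-capped polyenoic chains by lipoxygenases. The Fe(III)–OH centre removes one hydrogen of the bis-allylic C11H2 by proton-coupled electron transfer and leaves a planar pentadienyl radical over C9–C13. Dioxygen reaches this radical only through the protein channel that ends at C9 and on the face opposite to the departed hydrogen (antarafacial), so C9–O should form with R configuration under pure catalyst control, 9 being achiral. Bond formation at C9 localises the π-bonds as C10=C11, which becomes E because the radical is held in its extended shape, and C12=C13, which keeps Z, while C6=C7 and C15=C16 are not touched. The peroxyl radical takes electron and proton back from Fe(II)–OH2 to give 10 and the resting enzyme. The step needs position selectivity (C11–H and not C8–H or C14–H, C9 and not C13): this enzyme class is taken to measure from the methyl end that enters the pocket first, which places C11 (ω8) at the iron, while the head stays at the mouth of the channel, where the acylphloroglucinol, a vinylogous acid that is partly ionised at pH 8.5 and a poor reductant because its meta-hydroxyls allow no quinone, takes the place of a carboxylate. No ring is closed. TCEP then takes the outer oxygen of 10 without touching C9–O, so the configuration is kept, and unlike borohydride it leaves the aryl ketone alone.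

## Compound list

1 | stearidonic acid, (6Z,9Z,12Z,15Z)-octadeca-6,9,12,15-tetraenoic acid | CC/C=C\C/C=C\C/C=C\C/C=C\CCCCC(=O)O | starting material
2 | (6Z,9Z,12Z,15Z)-1-(imidazol-1-yl)octadeca-6,9,12,15-tetraen-1-one (acyl imidazolide) | CC/C=C\C/C=C\C/C=C\C/C=C\CCCCC(=O)n1ccnc1 | intermediate
3 | (6Z,9Z,12Z,15Z)-N-methoxy-N-methyloctadeca-6,9,12,15-tetraenamide | CC/C=C\C/C=C\C/C=C\C/C=C\CCCCC(=O)N(C)OC | intermediate
4 | phloroglucinol (benzene-1,3,5-triol) | Oc1cc(O)cc(O)c1 | starting material
5 | 1,3,5-tris(methoxymethoxy)benzene | COCOc1cc(OCOC)cc(OCOC)c1 | intermediate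
6 | 2,4,6-tris(methoxymethoxy)phenyllithium | [Li]c1c(OCOC)cc(OCOC)cc1OCOC | intermediate
7 | lithium (6Z,9Z,12Z,15Z)-1-[methoxy(methyl)amino]-1-[2,4,6-tris(methoxymethoxy)phenyl]octadeca-6,9,12,15-tetraen-1-olate (tetrahedral adduct, racemic at C1) | CC/C=C\C/C=C\C/C=C\C/C=C\CCCCC(O[Li])(N(C)OC)c1c(OCOC)cc(OCOC)cc1OCOC | intermediate
8 | (6Z,9Z,12Z,15Z)-1-[2,4,6-tris(methoxymethoxy)phenyl]octadeca-6,9,12,15-tetraen-1-one | CC/C=C\C/C=C\C/C=C\C/C=C\CCCCC(=O)c1c(OCOC)cc(OCOC)cc1OCOC | intermediate
9 | (6Z,9Z,12Z,15Z)-1-(2,4,6-trihydroxyphenyl)octadeca-6,9,12,15-tetraen-1-one | CC/C=C\C/C=C\C/C=C\C/C=C\CCCCC(=O)c1c(O)cc(O)cc1O | intermediate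
10 | (6Z,9R,10E,12Z,15Z)-9-hydroperoxy-1-(2,4,6-trihydroxyphenyl)octadeca-6,10,12,15-tetraen-1-one | CC/C=C\C/C=C\C=C\[C@H](OO)C/C=C\CCCCC(=O)c1c(O)cc(O)cc1O | intermediate
11 | (6Z,9R,10E,12Z,15Z)-9-hydroxy-1-(2,4,6-trihydroxyphenyl)octadeca-6,10,12,15-tetraen-1-one (CNP0107106.1) | CC/C=C\C/C=C\C=C\[C@H](O)C/C=C\CCCCC(=O)c1c(O)cc(O)cc1O | target

## Step count and least certain steps

Total step count: 5. Longest linear sequence: 4 (steps 1, 3, 4, 5, or steps 2, 3, 4, 5).

**Step 5 (key step).** The most likely failure is loss of register or of activity.
- The aromatic head may sit at the channel mouth in a way that shifts the chain. Hydrogen abstraction would then move to C8 or C14, or dioxygen would be captured at C13.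
- The phenol may reduce the ferric iron and stall the cycle.
- The product keeps a 12Z,15Z-pentadiene, so a second dioxygenation can set in once 9 is used up.
- Poor dispersion of the substrate in buffer may slow the enzyme so far that racemic autoxidation competes.

The fallback oxygenates first and joins later. It sets out from 1 and comes back to the route at 11.
- 1 is offered to the same enzyme as the free acid, the native substrate class. This gives (6Z,9R,10E,12Z,15Z)-9-hydroperoxyoctadeca-6,10,12,15-tetraenoic acid F1, which is reduced in the flask with TCEP to the 9R-hydroxy acid F2.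
- Coupling with N,O-dimethylhydroxylamine (EDC, HOBt, CH2Cl2) gives the hydroxy Weinreb amide F3. TBSCl and imidazole then give its silyl ether F4.
- Addition of 6 as in step 3 gives the silyl-protected tris-MOM ketone F5.
- The aryl MOM ethers are taken off without protic acid (TMSOTf, 2,2'-bipyridyl, CH2Cl2, 0 °C, then water) to give the silyl-protected triphenol F6.
- TBAF buffered with AcOH gives 11.

**Step 3.** The aryllithium carries two ortho substituents and may act as a base instead of a nucleophile. It could deprotonate C2 of the amide, induce loss of formaldehyde from the N–OMe group, or simply add too slowly at the temperature that the bis-allylic positions tolerate. The fallback replaces acyl substitution by carbonyl addition and oxidation. It sets out from 3 and comes back at 8.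
- DIBAL-H (THF, −78 °C) reduces 3 to (6Z,9Z,12Z,15Z)-octadeca-6,9,12,15-tetraenal F7.
- The much more electrophilic aldehyde takes up 6 at −78 °C to give the racemic benzylic carbinol F8.
- Dess–Martin periodinane buffered with NaHCO3 oxidises F8 to 8.

**Step 4.** The methoxymethyl cation or formaldehyde set free may be recaptured by the nucleophilic ring carbons C3' and C5' (hydroxymethylation, methylene bridging between two rings). The para MOM ether, which has no neighbouring carbonyl, may lag behind and call for harsher acid, under which O-methylation of the ring by methanol can begin. The fallback changes to a protecting group that leaves under neutral, formaldehyde-free conditions. It sets out from 4 (and 3) and comes back at 9.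
- Allyl bromide and K2CO3 in DMF convert 4 into 1,3,5-tris(allyloxy)benzene F9.
- NBS (CH2Cl2, −20 °C) gives 2-bromo-1,3,5-tris(allyloxy)benzene F10.
- Bromine–lithium exchange (n-BuLi, THF, −78 °C) gives 2,4,6-tris(allyloxy)phenyllithium F11. This adds to 3 to give the tris-allyl ketone F12.
- Pd(PPh3)4 (cat.) with morpholine in THF at rt removes the three allyl groups and gives 9. The skipped Z alkenes carry no leaving group and should be inert to Pd(0).

## Further compounds

F1 | step 5 | (6Z,9R,10E,12Z,15Z)-9-hydroperoxyoctadeca-6,10,12,15-tetraenoic acid | CC/C=C\C/C=C\C=C\[C@H](OO)C/C=C\CCCCC(=O)O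
F2 | step 5 | (6Z,9R,10E,12Z,15Z)-9-hydroxyoctadeca-6,10,12,15-tetraenoic acid | CC/C=C\C/C=C\C=C\[C@H](O)C/C=C\CCCCC(=O)O
F3 | step 5 | (6Z,9R,10E,12Z,15Z)-9-hydroxy-N-methoxy-N-methyloctadeca-6,10,12,15-tetraenamide | CC/C=C\C/C=C\C=C\[C@H](O)C/C=C\CCCCC(=O)N(C)OC
F4 | step 5 | (6Z,9R,10E,12Z,15Z)-9-(tert-butyldimethylsilyloxy)-N-methoxy-N-methyloctadeca-6,10,12,15-tetraenamide | CC/C=C\C/C=C\C=C\[C@H](O[Si](C)(C)C(C)(C)C)C/C=C\CCCCC(=O)N(C)OC
F5 | step 5 | (6Z,9R,10E,12Z,15Z)-9-(tert-butyldimethylsilyloxy)-1-[2,4,6-tris(methoxymethoxy)phenyl]octadeca-6,10,12,15-tetraen-1-one | CC/C=C\C/C=C\C=C\[C@H](O[Si](C)(C)C(C)(C)C)C/C=C\CCCCC(=O)c1c(OCOC)cc(OCOC)cc1OCOC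
F6 | step 5 | (6Z,9R,10E,12Z,15Z)-9-(tert-butyldimethylsilyloxy)-1-(2,4,6-trihydroxyphenyl)octadeca-6,10,12,15-tetraen-1-one | CC/C=C\C/C=C\C=C\[C@H](O[Si](C)(C)C(C)(C)C)C/C=C\CCCCC(=O)c1c(O)cc(O)cc1O
F7 | step 3 | (6Z,9Z,12Z,15Z)-octadeca-6,9,12,15-tetraenal | CC/C=C\C/C=C\C/C=C\C/C=C\CCCCC=O
F8 | step 3 | (6Z,9Z,12Z,15Z)-1-[2,4,6-tris(methoxymethoxy)phenyl]octadeca-6,9,12,15-tetraen-1-ol (racemic) | CC/C=C\C/C=C\C/C=C\C/C=C\CCCCC(O)c1c(OCOC)cc(OCOC)cc1OCOC
F9 | step 4 | 1,3,5-tris(allyloxy)benzene | C=CCOc1cc(OCC=C)cc(OCC=C)c1
F10 | step 4 | 2-bromo-1,3,5-tris(allyloxy)benzene | Brc1c(OCC=C)cc(OCC=C)cc1OCC=C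
F11 | step 4 | 2,4,6-tris(allyloxy)phenyllithium | [Li]c1c(OCC=C)cc(OCC=C)cc1OCC=C
F12 | step 4 | (6Z,9Z,12Z,15Z)-1-[2,4,6-tris(allyloxy)phenyl]octadeca-6,9,12,15-tetraen-1-one | CC/C=C\C/C=C\C/C=C\C/C=C\CCCCC(=O)c1c(OCC=C)cc(OCC=C)cc1OCC=C
A1 | alternative 1 | (2E,4R,6Z)-4-(tert-butyldimethylsilyloxy)-12-oxo-12-[2,4,6-tris(methoxymethoxy)phenyl]dodeca-2,6-dienal | O=C/C=C/[C@H](O[Si](C)(C)C(C)(C)C)C/C=C\CCCCC(=O)c1c(OCOC)cc(OCOC)cc1OCOC
A2 | alternative 1 | (Z)-hex-3-en-1-yl(triphenyl)phosphonium bromide | CC/C=C\CC[P+](c1ccccc1)(c1ccccc1)c1ccccc1.[Br-]
A3 | alternative 2 | (6Z,10E,12Z,15Z)-1-(2,4,6-trihydroxyphenyl)octadeca-6,10,12,15-tetraene-1,9-dione | CC/C=C\C/C=C\C=C\C(=O)C/C=C\CCCCC(=O)c1c(O)cc(O)cc1O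
A4 | alternative 3 | (6Z,9R,10E)-9-(tert-butyldimethylsilyloxy)-11-iodo-1-[2,4,6-tris(methoxymethoxy)phenyl]undeca-6,10-dien-1-one | I/C=C/[C@H](O[Si](C)(C)C(C)(C)C)C/C=C\CCCCC(=O)c1c(OCOC)cc(OCOC)cc1OCOC
A5 | alternative 3 | (Z)-hept-4-en-1-yne | C#CC/C=C\CC
A6 | alternative 3 | (6Z,9R,10E,15Z)-9-(tert-butyldimethylsilyloxy)-1-[2,4,6-tris(methoxymethoxy)phenyl]octadeca-6,10,15-trien-12-yn-1-one | CC/C=C\CC#C/C=C/[C@H](O[Si](C)(C)C(C)(C)C)C/C=C\CCCCC(=O)c1c(OCOC)cc(OCOC)cc1OCOC
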